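**Retrosynthetic overview**
- The target comes from fluoride desilylation and MnO2 allylic oxidation of a C40 (3R,6R,3'R,6'R)-ε,ε-carotene-3,3'-diol mono-triethylsilyl ether, so the base-labile 3-oxo ring A appears only after all olefinations.
- C40 = C15 + C10 + C15: two successive Horner–Wadsworth–Emmons olefinations (C11'=C12', then C11=C12) of a C10 triene bisphosphonate, made from the commercial C10 dialdehyde, with two C15 dienals.
- Both C15 dienals (ring B as OSiEt3, ring A as free OH) come from one (3R,6R)-3-hydroxy C15 nitrile, made by CBS reduction, C3 allylic oxidation and cyanomethylphosphonate olefination of (R)-α-ionone.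
- Ring order: ring A and ring B are the same cyclohexene, made once and first by the proposed enantioselective Brønsted-acid cyclisation of pseudoionone to (R)-α-ionone, which closes the ring and sets C6 and C6'.

Assumption: ring positions use carotenoid numbering (C3, C6, C3', C6'); geometrically pure (3E,5E)-pseudoionone is taken as the commercial material, and whichever antipode of the new acid catalyst delivers (R)-α-ionone is the one meant.

**Route**

Step 1
Reactants: 1 (3E,5E)-6,10-dimethylundeca-3,5,9-trien-2-one (pseudoionone)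
Product: 2 (R)-α-ionone [(3E)-4-[(1R)-2,6,6-trimethylcyclohex-2-en-1-yl]but-3-en-2-one]
Conditions: imidodiphosphorimidate Brønsted acid (3 mol %, with the enantiomer chosen to give 2; two homochiral 3,3'-bis[3,5-bis(trifluoromethyl)phenyl]-1,1'-bi-2-naphthol units, each phosphorus bearing =N–SO2CF3, the two phosphorus atoms bridged by N–H), (CF3)2CHOH/CH2Cl2 1:4, −40 °C, stopped at about 90% conversion with Et3N
Reagents that add atoms: none
Why: Proposed new method: the confined, strongly acidic chiral imidodiphosphorimidate protonates the electron-rich remote Me2C=CH alkene (the dienone carbonyl only hydrogen-bonds reversibly in the fluoroalcohol), the tertiary cation stays ion-paired inside the chiral anion pocket, the 5E alkene folds chair-like and attacks through one enantiotopic face to close the six-membered ring and set the single ring stereocentre (C6, R), and the basic counter-anion removes the neighbouring ring CH2 proton kinetically to give the non-conjugated α-alkene instead of β-ionone; the closest known reactions are the racemic H3PO4 cyclisation of pseudoionone and imidodiphosphorimidate-catalysed enantioselective cation–olefin polyene cyclisations in fluorinated alcohols, which have not been shown on a dienone-terminated substrate.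

Step 2
Reactants: 2 (R)-α-ionone
Product: 3 (2E,4E)-3-methyl-5-[(1R)-2,6,6-trimethylcyclohex-2-en-1-yl]penta-2,4-dienenitrile
Conditions: (EtO)2P(O)CH2CN (1.3 equiv), NaH (1.25 equiv), THF, 0 °C to rt; chromatography removes the minor 2Z isomer
Reagents that add atoms: diethyl cyanomethylphosphonate, CCOP(=O)(CC#N)OCC
Why: Horner–Wadsworth–Emmons olefination of the methyl ketone gives mainly the 2E nitrile (about 3:1 expected), and the stabilised phosphonate anion is far too weak a base to remove the C6 proton, so the ring stereocentre is carried through unchanged.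

Step 3
Reactants: 3 (2E,4E)-C15 nitrile
Product: 4 (2E,4E)-3-methyl-5-[(1R)-2,6,6-trimethyl-4-oxocyclohex-2-en-1-yl]penta-2,4-dienenitrile
Conditions: Rh2(cap)4 (dirhodium tetrakis(caprolactamate), 1 mol %), t-BuOOH (70% in water, 5 equiv), ClCH2CH2Cl, 40 °C, no added base
Reagents that add atoms: tert-butyl hydroperoxide, CC(C)(C)OO
Why: Radical allylic C–H oxidation (Kharasch-type tert-butylperoxyl chain) attacks the only accessible ring allylic CH2 (C3) because the C6–H bond is shielded by the gem-dimethyl and C5-methyl groups and lies in the plane of the side-chain alkene, and the neutral medium leaves the now acidic C6–H stereocentre untouched.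

Step 4
Reactants: 4 3-oxo C15 nitrile
Product: 5 (2E,4E)-5-[(1R,4R)-4-hydroxy-2,6,6-trimethylcyclohex-2-en-1-yl]-3-methylpenta-2,4-dienenitrile
Conditions: (S)-2-methyl-CBS-oxazaborolidine [(S)-1-methyl-3,3-diphenyltetrahydro-1H,3H-pyrrolo[1,2-c][1,3,2]oxazaborole] (0.2 equiv), catecholborane (1.5 equiv), toluene, −78 to −40 °C; then MeOH, aq. NaHCO3
Reagents that add atoms: none
Why: Corey–Bakshi–Shibata reduction, in which the (S)-oxazaborolidine binds the ring ketone with the alkenyl arm as the large group and delivers hydride to the face that gives the (R)-carbinol at C3, trans to the C6 side chain (reagent control), with 1,2-selectivity and no reaction at the nitrile.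

Step 5
Reactants: 5 (3R,6R)-3-hydroxy C15 nitrile
Product: 7 (2E,4E)-5-[(1R,4R)-4-hydroxy-2,6,6-trimethylcyclohex-2-en-1-yl]-3-methylpenta-2,4-dienal, via aluminated aldimine 6 (not isolated)
Conditions: i-Bu2AlH (2.5 equiv), CH2Cl2, −78 to −40 °C; then aq. KNaC4H4O6, rt
Reagents that add atoms: water, O
Why: Partial reduction of the conjugated nitrile by i-Bu2AlH stops at the N-aluminio imine (the first equivalent is used by the hydroxyl), and aqueous work-up hydrolyses it to the E-configured dienal without touching either stereocentre.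

Step 6
Reactants: 7 (3R,6R)-3-hydroxy C15 dienal
Product: 8 (2E,4E)-3-methyl-5-[(1R,4R)-2,6,6-trimethyl-4-(triethylsilyloxy)cyclohex-2-en-1-yl]penta-2,4-dienal
Conditions: Et3SiCl (1.2 equiv), imidazole (2.5 equiv), DMF, 0 °C
Reagents that add atoms: chlorotriethylsilane, CC[Si](Cl)(CC)CC
Why: Imidazole-promoted silylation (silyl ether protection) of the only hydroxyl marks ring B, leaves the dienal untouched and does not involve either stereocentre.

Step 7
Reactants: 9 (2E,4E,6E)-2,7-dimethylocta-2,4,6-trienedial (C10 dialdehyde)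
Product: 10 (2E,4E,6E)-2,7-dimethylocta-2,4,6-triene-1,8-diol
Conditions: NaBH4 (1.0 equiv), MeOH/THF 1:1, 0 °C
Reagents that add atoms: none
Why: Borohydride 1,2-reduction of both conjugated aldehydes gives the bis-allylic diol with the all-E triene intact.

Step 8
Reactants: 10 C10 diol
Product: 11 (2E,4E,6E)-1,8-dibromo-2,7-dimethylocta-2,4,6-triene
Conditions: PBr3 (0.75 equiv), pyridine (0.1 equiv), Et2O, −10 °C, dark; used crude
Reagents that add atoms: phosphorus tribromide, BrP(Br)Br
Why: Bromination of the primary allylic alcohols through their bromophosphite esters (nucleophilic substitution by bromide) gives the dibromide, which is the thermodynamically favoured all-E isomer.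

Step 9
Reactants: 11 C10 dibromide
Product: 12 tetraethyl [(2E,4E,6E)-2,7-dimethylocta-2,4,6-triene-1,8-diyl]bis(phosphonate)
Conditions: P(OEt)3 (4 equiv), 100 °C, EtBr distilled off
Reagents that add atoms: triethyl phosphite, CCOP(OCC)OCC
Why: Michaelis–Arbuzov reaction of the reactive primary allylic bromides with triethyl phosphite installs both phosphonates at the chain termini.

Step 10
Reactants: 8 ring B triethylsilyl C15 dienal; 12 C10 bisphosphonate
Product: 13 diethyl [(2E,4E,6E,8E,10E,12E)-2,7,11-trimethyl-13-[(1R,4R)-2,6,6-trimethyl-4-(triethylsilyloxy)cyclohex-2-en-1-yl]trideca-2,4,6,8,10,12-hexaen-1-yl]phosphonate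
Conditions: 12 (3 equiv), NaN(SiMe3)2 (1.0 equiv), THF, −78 °C; then 8 (1.0 equiv), −78 to 0 °C; excess 12 recovered by chromatography
Reagents that add atoms: none
Why: Horner–Wadsworth–Emmons olefination of the allylic phosphonate carbanion with the enal forms the C11'=C12' bond E-selectively, and mono-olefination is enforced by the threefold excess of 12, one equivalent of base and consumption of the aldehyde as the β-oxido phosphonate at −78 °C before any product is released.

Step 11
Reactants: 13 C25 phosphonate; 7 (3R,6R)-3-hydroxy C15 dienal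
Product: 14 (all-E,3R,6R,3'R,6'R)-3'-(triethylsilyloxy)-ε,ε-caroten-3-ol
Conditions: 13 (1.1 equiv), NaN(SiMe3)2 (1.1 equiv), THF, −78 °C; then 7 (1.0 equiv), −78 to 0 °C; recrystallisation to the all-E isomer
Reagents that add atoms: none
Why: A second Horner–Wadsworth–Emmons olefination forms the C11=C12 bond E-selectively and completes the C40 chain, the free hydroxyl of 7 being tolerated because the delocalised polyenyl phosphonate anion is less basic than an alkoxide.

Step 12
Reactants: 14 C40 mono-silyl diol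
Product: 15 (all-E,6R,3'R,6'R)-3'-(triethylsilyloxy)-ε,ε-caroten-3-one
Conditions: activated MnO2 (20 equiv), CH2Cl2, rt, dark, argon
Reagents that add atoms: none
Why: Heterogeneous MnO2 oxidation of the only free hydroxyl, which is allylic, gives the ring A enone under neutral conditions that neither epimerise C6 nor touch the silyl ether or the polyene.

Step 13
Reactants: 15 C40 silyl ether ketone
Product: 16 (all-E,6R,3'R,6'R)-3'-hydroxy-ε,ε-caroten-3-one (target CNP0344065.2)
Conditions: HF·pyridine, pyridine, THF, 0 °C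
Reagents that add atoms: none
Why: Fluoride-mediated Si–O cleavage (desilylation) under buffered, weakly acidic conditions frees the (3'R)-hydroxyl while avoiding base, which would epimerise or isomerise the 3-oxo ring A at C6, and strong acid, which would ionise the allylic C3'–O bond.

**Compound list**
1 | (3E,5E)-6,10-dimethylundeca-3,5,9-trien-2-one (pseudoionone) | CC(=O)/C=C/C=C(\C)CCC=C(C)C | starting material
2 | (R)-α-ionone, (3E)-4-[(1R)-2,6,6-trimethylcyclohex-2-en-1-yl]but-3-en-2-one | CC(=O)/C=C/[C@H]1C(C)=CCCC1(C)C | intermediate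
3 | (2E,4E)-3-methyl-5-[(1R)-2,6,6-trimethylcyclohex-2-en-1-yl]penta-2,4-dienenitrile | N#C/C=C(C)/C=C/[C@H]1C(C)=CCCC1(C)C | intermediate
4 | (2E,4E)-3-methyl-5-[(1R)-2,6,6-trimethyl-4-oxocyclohex-2-en-1-yl]penta-2,4-dienenitrile | N#C/C=C(C)/C=C/[C@H]1C(C)=CC(=O)CC1(C)C | intermediate
5 | (2E,4E)-5-[(1R,4R)-4-hydroxy-2,6,6-trimethylcyclohex-2-en-1-yl]-3-methylpenta-2,4-dienenitrile | N#C/C=C(C)/C=C/[C@H]1C(C)=C[C@H](O)CC1(C)C | intermediate
6 | aluminated aldimine (N-diisobutylaluminio imine and O-diisobutylaluminium alkoxide of 7; not isolated, hydrolysed on work-up) | CC(C)C[Al](CC(C)C)N=C/C=C(C)/C=C/[C@H]1C(C)=C[C@H](O[Al](CC(C)C)CC(C)C)CC1(C)C | intermediate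
7 | (2E,4E)-5-[(1R,4R)-4-hydroxy-2,6,6-trimethylcyclohex-2-en-1-yl]-3-methylpenta-2,4-dienal | O=C/C=C(C)/C=C/[C@H]1C(C)=C[C@H](O)CC1(C)C | intermediate
8 | (2E,4E)-3-methyl-5-[(1R,4R)-2,6,6-trimethyl-4-(triethylsilyloxy)cyclohex-2-en-1-yl]penta-2,4-dienal | O=C/C=C(C)/C=C/[C@H]1C(C)=C[C@H](O[Si](CC)(CC)CC)CC1(C)C | intermediate
9 | (2E,4E,6E)-2,7-dimethylocta-2,4,6-trienedial | O=C/C(C)=C/C=C/C=C(C)/C=O | starting material
10 | (2E,4E,6E)-2,7-dimethylocta-2,4,6-triene-1,8-diol | OC/C(C)=C/C=C/C=C(C)/CO | intermediate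
11 | (2E,4E,6E)-1,8-dibromo-2,7-dimethylocta-2,4,6-triene | BrC/C(C)=C/C=C/C=C(C)/CBr | intermediate
12 | tetraethyl [(2E,4E,6E)-2,7-dimethylocta-2,4,6-triene-1,8-diyl]bis(phosphonate) | CCOP(=O)(OCC)C/C(C)=C/C=C/C=C(C)/CP(=O)(OCC)OCC | intermediate
13 | diethyl [(2E,4E,6E,8E,10E,12E)-2,7,11-trimethyl-13-[(1R,4R)-2,6,6-trimethyl-4-(triethylsilyloxy)cyclohex-2-en-1-yl]trideca-2,4,6,8,10,12-hexaen-1-yl]phosphonate | CCOP(=O)(OCC)C/C(C)=C/C=C/C=C(C)/C=C/C=C(C)/C=C/[C@H]1C(C)=C[C@H](O[Si](CC)(CC)CC)CC1(C)C | intermediate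
14 | (all-E,3R,6R,3'R,6'R)-3'-(triethylsilyloxy)-ε,ε-caroten-3-ol (ring A free 3-OH, ring B 3'-OSiEt3) | CC1=C[C@H](O)CC(C)(C)[C@H]1/C=C/C(C)=C/C=C/C(C)=C/C=C/C=C(C)/C=C/C=C(C)/C=C/[C@H]1C(C)=C[C@H](O[Si](CC)(CC)CC)CC1(C)C | intermediate
15 | (all-E,6R,3'R,6'R)-3'-(triethylsilyloxy)-ε,ε-caroten-3-one | CC1=CC(=O)CC(C)(C)[C@H]1/C=C/C(C)=C/C=C/C(C)=C/C=C/C=C(C)/C=C/C=C(C)/C=C/[C@H]1C(C)=C[C@H](O[Si](CC)(CC)CC)CC1(C)C | intermediate
16 | (all-E,6R,3'R,6'R)-3'-hydroxy-ε,ε-caroten-3-one | CC1=CC(=O)CC(C)(C)[C@H]1/C=C/C(C)=C/C=C/C(C)=C/C=C/C=C(C)/C=C/C=C(C)/C=C/[C@H]1C(C)=C[C@H](O)CC1(C)C | target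

**Step count and risks**

Total step count: 13. Longest linear sequence: 10 steps (steps 1, 2, 3, 4, 5, 6, 10, 11, 12, 13, from 1 to 16).

Three steps most likely to fail:

Step 1 (the proposed new cyclisation). The dienone may bind the acid and stop turnover, the ee may be low, or β-ionone may form. The fallback uses known chemistry, sets out from 1 and comes back at 2. Compound 1 is cyclised with 85% H3PO4 in toluene at 80 °C to racemic α-ionone F1. F1 is resolved by preparative supercritical-fluid chromatography on a cellulose tris(3,5-dimethylphenylcarbamate) column. The (R)-enantiomer is 2, and the unwanted (S)-α-ionone F2 is set aside.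

Step 4 (CBS reduction). The required hydride delivery is on the face syn to the C6 side chain, which is probably mismatched with the substrate's own bias, so the trans:cis ratio may be poor. The fallback sets out from 4 and comes back at 5. Reduction of 4 with NaBH4 and CeCl3·7H2O in MeOH at −40 °C gives 5 together with its C3 epimer, (2E,4E)-5-[(1R,4S)-4-hydroxy-2,6,6-trimethylcyclohex-2-en-1-yl]-3-methylpenta-2,4-dienenitrile F3, and the two are separated by chromatography. F3 is inverted by a Mitsunobu reaction (4-nitrobenzoic acid, PPh3, DIAD, toluene, 0 °C) to (1R,4R)-4-[(1E,3E)-4-cyano-3-methylbuta-1,3-dien-1-yl]-3,5,5-trimethylcyclohex-2-en-1-yl 4-nitrobenzoate F4. Methanolysis of F4 with K2CO3 in MeOH at 0 °C gives 5.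

Step 10 (mono-olefination of the symmetric bisphosphonate). Double olefination or anion scrambling may erode the yield of 13. The fallback sets out from 7 and 12 and comes back at 16, bypassing the protecting group. Bisphosphonate 12 (1 equiv, 2.1 equiv NaN(SiMe3)2, THF, −78 to 0 °C) is olefinated twice with 7 (2.2 equiv) to give the symmetric (all-E,3R,6R,3'R,6'R)-ε,ε-carotene-3,3'-diol F5. F5 is then oxidised with a deficit of activated MnO2 in CH2Cl2, stopped near half conversion, which gives 16 directly. Unreacted F5 is recycled and the over-oxidised (all-E,6R,6'R)-ε,ε-carotene-3,3'-dione F6 is removed by chromatography.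

**Further compounds**
F1 | step 1 | racemic α-ionone, (3E)-4-(2,6,6-trimethylcyclohex-2-en-1-yl)but-3-en-2-one | CC(=O)/C=C/C1C(C)=CCCC1(C)C
F2 | step 1 | (S)-α-ionone, (3E)-4-[(1S)-2,6,6-trimethylcyclohex-2-en-1-yl]but-3-en-2-one | CC(=O)/C=C/[C@@H]1C(C)=CCCC1(C)C
F3 | step 4 | (2E,4E)-5-[(1R,4S)-4-hydroxy-2,6,6-trimethylcyclohex-2-en-1-yl]-3-methylpenta-2,4-dienenitrile | N#C/C=C(C)/C=C/[C@H]1C(C)=C[C@@H](O)CC1(C)C
F4 | step 4 | (1R,4R)-4-[(1E,3E)-4-cyano-3-methylbuta-1,3-dien-1-yl]-3,5,5-trimethylcyclohex-2-en-1-yl 4-nitrobenzoate | N#C/C=C(C)/C=C/[C@H]1C(C)=C[C@H](OC(=O)c2ccc(cc2)[N+](=O)[O-])CC1(C)C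
F5 | step 10 | (all-E,3R,6R,3'R,6'R)-ε,ε-carotene-3,3'-diol | CC1=C[C@H](O)CC(C)(C)[C@H]1/C=C/C(C)=C/C=C/C(C)=C/C=C/C=C(C)/C=C/C=C(C)/C=C/[C@H]1C(C)=C[C@H](O)CC1(C)C
F6 | step 10 | (all-E,6R,6'R)-ε,ε-carotene-3,3'-dione | CC1=CC(=O)CC(C)(C)[C@H]1/C=C/C(C)=C/C=C/C(C)=C/C=C/C=C(C)/C=C/C=C(C)/C=C/[C@H]1C(C)=CC(=O)CC1(C)C
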